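The flavone is traced back to a 2,4,6-trihydroxyphenyl chalcone, and this to an open chain in which ring A is still a 4-hydroxy-2-pyrone. The disconnection rests on ring A: it bears oxygen at C5, C7 and C8a, each separated by one carbon, and its acyl carbon C4 is attached at C4a, the acetate-derived phloroglucinol pattern of a polyketide. In one operation Mg(OMe)2 in methanol unmasks the pyrone as a 3,5,7-triketo ester and closes ring A by Claisen condensation (bond C4a–C5) with aromatisation. The precursor already carries the prenylated, MOM-protected ring B, C2, the methoxylated C3 and C4 as an α-methoxy enone tied by one methylene to C6 of the pyrone.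

Key step: step 7

Assumption: the enol ether double bond made in step 5 is taken as Z (aryl trans to the carbonyl), the thermodynamically preferred geometry. It is erased when ring C forms, so any minor E isomer would converge on the same flavone.

Step 1
Reactants: 1 vanillin; 2 3-chloro-3-methylbut-1-yne
Product: 3 3-methoxy-4-(2-methylbut-3-yn-2-yloxy)benzaldehyde
Conditions: DBU, CuCl2·2H2O (cat.), MeCN, 0 °C to rt
Reagents that add atoms: none
Why: Copper-catalysed propargylic etherification, in which the copper acetylide of 2 ionises at the tertiary carbon and the phenoxide of 1 captures it there; this is an established way to hindered aryl 1,1-dimethylpropargyl ethers and tolerates the aldehyde.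

Step 2
Reactants: 3 3-methoxy-4-(2-methylbut-3-yn-2-yloxy)benzaldehyde
Product: 4 3-methoxy-4-(2-methylbut-3-en-2-yloxy)benzaldehyde
Conditions: H2 (1 atm), Pd/CaCO3 poisoned with Pb(OAc)2, quinoline, EtOAc, rt
Reagents that add atoms: none
Why: Lindlar semi-hydrogenation of the terminal alkyne should stop at the alkene when hydrogen uptake is limited to one equivalent, and the aromatic aldehyde is not reduced over the poisoned catalyst.

Step 3
Reactants: 4 3-methoxy-4-(2-methylbut-3-en-2-yloxy)benzaldehyde
Product: 5 4-hydroxy-3-methoxy-5-(3-methylbut-2-enyl)benzaldehyde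
Conditions: PhNEt2, 160 °C
Reagents that add atoms: none
Why: Aromatic Claisen rearrangement ([3,3]-sigmatropic shift, then enolisation) delivers the allyl unit with allylic inversion to C5, the only free ortho position, so the tertiary ether becomes the linear prenyl group.

Step 4
Reactants: 5 4-hydroxy-3-methoxy-5-(3-methylbut-2-enyl)benzaldehyde
Product: 6 3-methoxy-4-(methoxymethoxy)-5-(3-methylbut-2-enyl)benzaldehyde
Conditions: MOMCl, iPr2NEt, CH2Cl2, 0 °C to rt
Reagents that add atoms: chloromethyl methyl ether, COCCl
Why: Williamson-type O-alkylation of the acidic phenol gives the MOM acetal, which withstands every later basic step and keeps the phenol away from the prenyl alkene in step 8.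

Step 5
Reactants: 6 3-methoxy-4-(methoxymethoxy)-5-(3-methylbut-2-enyl)benzaldehyde; 7 methyl methoxyacetate
Product: 8 methyl (Z)-2-methoxy-3-[3-methoxy-4-(methoxymethoxy)-5-(3-methylbut-2-enyl)phenyl]prop-2-enoate
Conditions: 7 (3 equiv), NaOMe (1.5 equiv), MeOH, reflux
Reagents that add atoms: none
Why: Alkoxide-mediated aldol condensation (Claisen–Schmidt type) of the ester enolate with the non-enolisable aldehyde, then E1cB loss of water; reversibility places the aryl group trans to the ester, and a second equivalent of 7 is sacrificed to take up the hydroxide formed.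

Step 6
Reactants: 8 methyl (Z)-2-methoxy-3-[3-methoxy-4-(methoxymethoxy)-5-(3-methylbut-2-enyl)phenyl]prop-2-enoate; 9 4-hydroxy-6-methyl-2H-pyran-2-one
Product: 10 4-hydroxy-6-[(Z)-3-methoxy-4-[3-methoxy-4-(methoxymethoxy)-5-(3-methylbut-2-enyl)phenyl]-2-oxobut-3-enyl]pyran-2-one
Conditions: 9 (2.2 equiv), LiN(iPr)2 (4.5 equiv), THF, −78 to −20 °C; then 8, −78 °C to rt; cold 1 M HCl
Reagents that add atoms: none
Why: Claisen-type C-acylation of the pyrone dianion at its 6-methyl carbanion, the last-formed and most nucleophilic site; the surplus dianion deprotonates the product so that no second addition occurs, and 1,4-addition is disfavoured by the hard lithium carbanion at low temperature and by the aryl- and methoxy-substituted alkene.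

Step 7
Reactants: 10 4-hydroxy-6-[(Z)-3-methoxy-4-[3-methoxy-4-(methoxymethoxy)-5-(3-methylbut-2-enyl)phenyl]-2-oxobut-3-enyl]pyran-2-one
Product: 12 (Z)-2-methoxy-3-[3-methoxy-4-(methoxymethoxy)-5-(3-methylbut-2-enyl)phenyl]-1-(2,4,6-trihydroxyphenyl)prop-2-en-1-one, via triketo ester 11 (not isolated)
Conditions: Mg(OMe)2 (8 equiv), MeOH (degassed), reflux; cold 1 M HCl to pH 4
Reagents that add atoms: none
Why: Magnesium-bound methoxide adds to the lactone carbonyl of 10 and the pyrone opens to the magnesium chelate of the methyl 3,5,7-trioxo ester 11; its doubly activated methylene between the 5-keto group and the enone carbonyl (the future C4a) then attacks the ester carbon (the future C5), methoxide is expelled and three enolisations aromatise the new ring. The closest known reaction type is this very one, the base-induced opening of 6-(2-oxoalkyl)-4-hydroxy-2-pyrones followed by intramolecular Claisen (Dieckmann-type) condensation of the triketo ester to an acylphloroglucinol, which mirrors the chalcone synthase folding. Ring A closes in the 6-exo-trig mode, the enolate carbon adding to an ester C=O whose oxygen stays outside the forming ring. No stereocentre is created and the enol ether double bond is not involved. The selectivity needed is Claisen folding over aldol folding (ester α-carbon onto the enone carbonyl, which would give a styryl resorcylate): the magnesium chelate holds the central enolate next to the ester, methanol keeps the chain end an ester and not an inert carboxylate, and the only aldol acceptor is the α-methoxy enone carbonyl, which is cross-conjugated, donor-substituted and hindered.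

Step 8
Reactants: 12 (Z)-2-methoxy-3-[3-methoxy-4-(methoxymethoxy)-5-(3-methylbut-2-enyl)phenyl]-1-(2,4,6-trihydroxyphenyl)prop-2-en-1-one
Product: 14 5,7-dihydroxy-3-methoxy-2-[3-methoxy-4-(methoxymethoxy)-5-(3-methylbut-2-enyl)phenyl]chromen-4-one, via 3-methoxyflavanone 13 (not isolated)
Conditions: Pd(O2CCF3)2 (10 mol%), O2 (1 atm), DMSO, 100 °C
Reagents that add atoms: none
Why: Oxidative cyclisation of a 2'-hydroxychalcone to a flavone with divalent palladium and O2: conjugate addition of either of the two equivalent ortho hydroxyls gives flavanone 13, whose palladium enolate at C3 loses H–C2 by β-hydride elimination, and O2 returns zerovalent palladium to divalent palladium; the MOM group prevents Wacker-type oxypalladation of the prenyl alkene by the ring B phenol, and any 12 that has already closed to 13 on work-up of step 7 converges here.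

Step 9
Reactants: 14 5,7-dihydroxy-3-methoxy-2-[3-methoxy-4-(methoxymethoxy)-5-(3-methylbut-2-enyl)phenyl]chromen-4-one
Product: 15 dodoviscin J, 5,7-dihydroxy-2-[4-hydroxy-3-methoxy-5-(3-methylbut-2-enyl)phenyl]-3-methoxychromen-4-one
Conditions: HCl (1 M), MeOH, 40 °C
Reagents that add atoms: none
Why: Acid-catalysed acetal solvolysis transfers the methoxymethyl group to methanol; the dilute acid and mild temperature should be too weak to add the freed phenol across the trisubstituted prenyl alkene if the reaction is stopped at full conversion.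

Compound list
1 | vanillin (4-hydroxy-3-methoxybenzaldehyde) | COc1cc(C=O)ccc1O | starting material
2 | 3-chloro-3-methylbut-1-yne | CC(C)(Cl)C#C | starting material
3 | 3-methoxy-4-(2-methylbut-3-yn-2-yloxy)benzaldehyde | COc1cc(C=O)ccc1OC(C)(C)C#C | intermediate
4 | 3-methoxy-4-(2-methylbut-3-en-2-yloxy)benzaldehyde | COc1cc(C=O)ccc1OC(C)(C)C=C | intermediate
5 | 4-hydroxy-3-methoxy-5-(3-methylbut-2-enyl)benzaldehyde | COc1cc(C=O)cc(CC=C(C)C)c1O | intermediate
6 | 3-methoxy-4-(methoxymethoxy)-5-(3-methylbut-2-enyl)benzaldehyde | COCOc1c(OC)cc(C=O)cc1CC=C(C)C | intermediate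
7 | methyl methoxyacetate | COCC(=O)OC | starting material
8 | methyl (Z)-2-methoxy-3-[3-methoxy-4-(methoxymethoxy)-5-(3-methylbut-2-enyl)phenyl]prop-2-enoate | CO/C(C(=O)OC)=C\c1cc(OC)c(OCOC)c(CC=C(C)C)c1 | intermediate
9 | 4-hydroxy-6-methyl-2H-pyran-2-one | Cc1cc(O)cc(=O)o1 | starting material
10 | 4-hydroxy-6-[(Z)-3-methoxy-4-[3-methoxy-4-(methoxymethoxy)-5-(3-methylbut-2-enyl)phenyl]-2-oxobut-3-enyl]pyran-2-one | CO/C(C(=O)Cc1cc(O)cc(=O)o1)=C\c1cc(OC)c(OCOC)c(CC=C(C)C)c1 | intermediate
11 | methyl (Z)-8-methoxy-9-[3-methoxy-4-(methoxymethoxy)-5-(3-methylbut-2-enyl)phenyl]-3,5,7-trioxonon-8-enoate (triketo ester, present as its magnesium chelate, not isolated) | COC(=O)CC(=O)CC(=O)CC(=O)/C(OC)=C/c1cc(OC)c(OCOC)c(CC=C(C)C)c1 | intermediate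
12 | (Z)-2-methoxy-3-[3-methoxy-4-(methoxymethoxy)-5-(3-methylbut-2-enyl)phenyl]-1-(2,4,6-trihydroxyphenyl)prop-2-en-1-one | CO/C(C(=O)c1c(O)cc(O)cc1O)=C\c1cc(OC)c(OCOC)c(CC=C(C)C)c1 | intermediate
13 | 5,7-dihydroxy-3-methoxy-2-[3-methoxy-4-(methoxymethoxy)-5-(3-methylbut-2-enyl)phenyl]chroman-4-one (3-methoxyflavanone, racemic, both C2/C3 diastereomers, stereocentres erased in the same step, not isolated) | COC1C(c2cc(OC)c(OCOC)c(CC=C(C)C)c2)Oc2cc(O)cc(O)c2C1=O | intermediate
14 | 5,7-dihydroxy-3-methoxy-2-[3-methoxy-4-(methoxymethoxy)-5-(3-methylbut-2-enyl)phenyl]chromen-4-one | COCOc1c(OC)cc(-c2oc3cc(O)cc(O)c3c(=O)c2OC)cc1CC=C(C)C | intermediate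
15 | dodoviscin J, 5,7-dihydroxy-2-[4-hydroxy-3-methoxy-5-(3-methylbut-2-enyl)phenyl]-3-methoxychromen-4-one (no stereocentres) | COc1cc(-c2oc3cc(O)cc(O)c3c(=O)c2OC)cc(CC=C(C)C)c1O | target

Total step count: 9. Longest linear sequence: 9 steps (from 1 to 15; 2, 7 and 9 are purchased and enter directly).

Steps most likely to fail

Step 7. After the lactone opens, the chain may fold the other way (aldol closure onto the enone carbonyl), the pyrone may simply re-form on acidification, or methoxide may add to the enone. The fallback gives up the polyketide folding and builds on a ready-made phloroglucinol. It sets out from 6 and comes back to the route at 15.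
- Purchased 2-methoxy-1-(2,4,6-trihydroxyphenyl)ethanone (COCC(=O)c1c(O)cc(O)cc1O) is protected twice with MOMCl and iPr2NEt in CH2Cl2 at 0 °C, the hydrogen-bonded hydroxyl staying free. This should give 1-[2-hydroxy-4,6-bis(methoxymethoxy)phenyl]-2-methoxyethanone F1.
- Claisen–Schmidt condensation of F1 with aldehyde 6 (KOH, EtOH, rt) should give (Z)-1-[2-hydroxy-4,6-bis(methoxymethoxy)phenyl]-2-methoxy-3-[3-methoxy-4-(methoxymethoxy)-5-(3-methylbut-2-enyl)phenyl]prop-2-en-1-one F2.
- Under the conditions of step 8 (Pd(O2CCF3)2, O2, DMSO, 100 °C), F2 should pass through the unisolated 3-methoxy-5,7-bis(methoxymethoxy)-2-[3-methoxy-4-(methoxymethoxy)-5-(3-methylbut-2-enyl)phenyl]chroman-4-one F3 to 3-methoxy-5,7-bis(methoxymethoxy)-2-[3-methoxy-4-(methoxymethoxy)-5-(3-methylbut-2-enyl)phenyl]chromen-4-one F4.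
- HCl in MeOH at 40 °C then removes all three MOM groups to give 15.

Step 6. The dianion may add in conjugate fashion to the acrylate, or proton transfer from the acidic product may quench the dianion and stall the acylation. The fallback changes the acyl donor to one that forms a stable chelated tetrahedral adduct. It sets out from 8 and comes back at 10.
- Me(MeO)NH·HCl and iPrMgCl in THF at −20 °C should convert 8 into (Z)-N,2-dimethoxy-N-methyl-3-[3-methoxy-4-(methoxymethoxy)-5-(3-methylbut-2-enyl)phenyl]prop-2-enamide F5.
- Addition of the lithium dianion of 9 to F5 (THF, −78 °C to 0 °C) gives a chelate that releases the ketone only on acidic work-up, delivering 10.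

Step 8. The palladium catalyst may engage the prenyl alkene (allylic palladation), traces of CF3CO2H may strip the MOM group so that the prenyl arm cyclises oxidatively, or the electron-rich ring A may be over-oxidised. The fallback is metal-free and runs in two stages. It sets out from 12 and comes back at 14.
- NaOAc in refluxing EtOH closes 12 to flavanone 13, which is isolated this time.
- I2 in pyridine at 90 °C dehydrogenates 13 by α-iodination and base-mediated loss of HI in a buffered medium that spares the MOM and prenyl groups, giving 14.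

Further compounds
F1 | step 7 | 1-[2-hydroxy-4,6-bis(methoxymethoxy)phenyl]-2-methoxyethanone | COCC(=O)c1c(O)cc(OCOC)cc1OCOC
F2 | step 7 | (Z)-1-[2-hydroxy-4,6-bis(methoxymethoxy)phenyl]-2-methoxy-3-[3-methoxy-4-(methoxymethoxy)-5-(3-methylbut-2-enyl)phenyl]prop-2-en-1-one | CO/C(C(=O)c1c(O)cc(OCOC)cc1OCOC)=C\c1cc(OC)c(OCOC)c(CC=C(C)C)c1
F3 | step 7 | 3-methoxy-5,7-bis(methoxymethoxy)-2-[3-methoxy-4-(methoxymethoxy)-5-(3-methylbut-2-enyl)phenyl]chroman-4-one (racemic, both C2/C3 diastereomers, not isolated) | COC1C(c2cc(OC)c(OCOC)c(CC=C(C)C)c2)Oc2cc(OCOC)cc(OCOC)c2C1=O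
F4 | step 7 | 3-methoxy-5,7-bis(methoxymethoxy)-2-[3-methoxy-4-(methoxymethoxy)-5-(3-methylbut-2-enyl)phenyl]chromen-4-one | COCOc1c(OC)cc(-c2oc3cc(OCOC)cc(OCOC)c3c(=O)c2OC)cc1CC=C(C)C
F5 | step 6 | (Z)-N,2-dimethoxy-N-methyl-3-[3-methoxy-4-(methoxymethoxy)-5-(3-methylbut-2-enyl)phenyl]prop-2-enamide | CO/C(C(=O)N(C)OC)=C\c1cc(OC)c(OCOC)c(CC=C(C)C)c1
F0 | step 8 | none | none
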